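**Plan**

- Retrosynthesis: the MOM ether on O4' and the 7-O–CH3 bond are cut first, then C5–C6 of ring A (enolate acylation), then C7–C8 (acetyl on the lateral carbon), C2–OAr (chloride displacement), the ring C bonds C4–C4a and O1–C2 (β-keto ester plus 3,3-dichloroacryloyl chloride), and last C8–C1' (prenylation of the acetoacetate dianion).
- Forward: the prenyl-bearing chain is made first, pyranone ring C is closed on it, the aryl ether and the acetyl group are added, and ring A is closed last; 7-O-methylation and loss of the MOM group finish the synthesis.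
- Enabling feature: ring A carries oxygen on C5 and C7 (1,3-related) and shares the C4a–C8a bond with ring C. A pyranone bearing the C5 carboxyl carbon on C4a and a methyl ketone chain (C8, C7 carbonyl, C6 methyl) on C8a already holds all six ring A atoms, so one C5–C6 acylation completes the arene.
- Stereochemistry: the target has no stereocentre and no stereogenic double bond; the only stereocentre on the way (C8 of the cyclisation precursor) is racemic and vanishes on aromatisation.

Key step: step 7

Remark: atoms are numbered as in the chromone of the target (O1, C2 to C8a, C1' for the prenyl CH2), also in the pyranone intermediates, whose names follow pyranone numbering. Enolates and other metalated forms of a numbered compound carry no number of their own.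

**Route**

Step 1
Reactants: 1 methyl acetoacetate; 2 prenyl bromide (1-bromo-3-methylbut-2-ene)
Product: 3 methyl 7-methyl-3-oxooct-6-enoate
Conditions: NaH (1.1 equiv), THF, 0 °C; n-BuLi (1.05 equiv), 0 °C; 2, 0 °C → rt; aq. HCl quench
Reagents that add atoms: none
Why: Weiler-type γ-alkylation of the acetoacetate dianion, in which the more basic terminal carbanion should be alkylated by the allylic bromide in an SN2 reaction, placing the future C8 next to the prenyl group and leaving the α-position free for ring C.

Step 2
Reactants: 4 3,3-dichloroacrylic acid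
Product: 5 3,3-dichloroacryloyl chloride
Conditions: (COCl)2, DMF (cat.), CH2Cl2, 0 °C → rt; concentrated and used crude
Reagents that add atoms: oxalyl chloride, ClC(=O)C(=O)Cl
Why: Standard acid chloride formation through the DMF-derived chloroiminium (Vilsmeier) intermediate, which the electron-poor dichlorovinyl group should tolerate.

Step 3
Reactants: 3 methyl 7-methyl-3-oxooct-6-enoate; 5 3,3-dichloroacryloyl chloride
Product: 7 methyl 6-chloro-2-(4-methylpent-3-en-1-yl)-4-oxo-4H-pyran-3-carboxylate, via enol triketone 6 (not isolated)
Conditions: MgCl2 (1.1 equiv), pyridine (2.2 equiv), CH2Cl2, 0 °C; 5, 0 °C → rt, then 40 °C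
Reagents that add atoms: none
Why: Rathke-type C-acylation of the magnesium chelate of the β-keto ester should give 6, whose ketone enol oxygen then adds to the dichlorovinyl carbon and expels chloride (addition–elimination, the nucleophilic vinylic substitution known for β,β-dichlorovinyl ketones with oxygen nucleophiles), closing the 4-pyranone in a 6-endo-trig mode and leaving one chlorine on C2 as a vinylogous acid chloride.

Step 4
Reactants: 8 hydroquinone
Product: 9 4-(methoxymethoxy)phenol
Conditions: 8 (3 equiv), NaH (1 equiv), DMF, 0 °C, argon; MOMCl (1 equiv), 0 °C → rt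
Reagents that add atoms: chloromethyl methyl ether, COCCl
Why: Williamson-type O-alkylation of the monosodium salt, in which the excess of diol keeps double protection low, should give the mono-ether, separable from diol and bis-ether by extraction and chromatography.

Step 5
Reactants: 7 methyl 6-chloro-2-(4-methylpent-3-en-1-yl)-4-oxo-4H-pyran-3-carboxylate; 9 4-(methoxymethoxy)phenol
Product: 10 methyl 6-[4-(methoxymethoxy)phenoxy]-2-(4-methylpent-3-en-1-yl)-4-oxo-4H-pyran-3-carboxylate
Conditions: K2CO3 (1.5 equiv), MeCN, 0 °C → rt
Reagents that add atoms: none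
Why: Addition–elimination (nucleophilic vinylic substitution) of the phenoxide at the vinylogous acid chloride carbon C2 should be fast and irreversible, whereas addition at the alkyl-bearing C8a has no leaving group and reverts.

Step 6
Reactants: 10 methyl 6-[4-(methoxymethoxy)phenoxy]-2-(4-methylpent-3-en-1-yl)-4-oxo-4H-pyran-3-carboxylate
Product: 12 methyl 6-[4-(methoxymethoxy)phenoxy]-2-(6-methyl-2-oxohept-5-en-3-yl)-4-oxo-4H-pyran-3-carboxylate (racemic), via lithium hemiaminal adduct 11 (not isolated)
Conditions: LiN(SiMe3)2 (1.15 equiv), THF, −78 °C; MeC(O)N(OMe)Me, −78 → −20 °C; AcOH, −78 °C, then pH 7 buffer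
Reagents that add atoms: N-methoxy-N-methylacetamide, CC(=O)N(C)OC
Why: Lateral (vinylogous) deprotonation of the C8 methylene, which is conjugated through C8a=C4a with both the C4 ketone and the C5 ester, followed by a Weinreb ketone synthesis should place the acetyl group on C8, because chelated adduct 11 resists a second addition and releases the ketone only on the cold acidic quench; the new C8 stereocentre is racemic and is destroyed in step 7.

Step 7
Reactants: 12 methyl 6-[4-(methoxymethoxy)phenoxy]-2-(6-methyl-2-oxohept-5-en-3-yl)-4-oxo-4H-pyran-3-carboxylate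
Product: 14 5,7-dihydroxy-2-[4-(methoxymethoxy)phenoxy]-8-(3-methylbut-2-en-1-yl)-4H-chromen-4-one, via ring A triketo tautomer 13 (not isolated)
Conditions: LiN(i-Pr)2 (2.5 equiv), THF, −78 → 0 °C; AcOH quench
Reagents that add atoms: none
Why: LiN(i-Pr)2 first takes the C8 proton, which lies between the ketone and the pyranone, and then one proton of the acetyl methyl group; the C6 terminus of this dianion adds to the C5 ester carbonyl, methoxide leaves, and triketo tautomer 13 enolises irreversibly to the aromatic 5,7-diol, which drives the condensation. The closest known reaction type is the Dieckmann (intramolecular Claisen) cyclisation of ortho-(2-oxopropyl) aryl esters and polyketo esters to fused resorcinols, familiar from biomimetic polyketide aromatisations. Ring A closes in a 6-(enolendo)-exo-trig mode, helped by the ring C double bond between C4a and C8a, which locks the ester carbon and the ketone chain on the same side and in one plane. No stereocentre is formed, and the racemic C8 centre of 12 becomes an sp2 carbon of the arene. The step needs carbon-over-oxygen and C6-over-C8 selectivity and must leave C2 untouched: attack from C8 would give a four-membered ring, closure through the C7 enolate oxygen to an enol lactone is reopened by the methoxide while C-acylation ends in an arene, and the bulky amide base acting on an already anionic substrate should not add to the aryloxy-bearing C2. Because C8 carries its prenyl group from step 1, no 6- versus 8-prenyl regiochemistry arises.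

Step 8
Reactants: 14 5,7-dihydroxy-2-[4-(methoxymethoxy)phenoxy]-8-(3-methylbut-2-en-1-yl)-4H-chromen-4-one
Product: 15 5-hydroxy-7-methoxy-2-[4-(methoxymethoxy)phenoxy]-8-(3-methylbut-2-en-1-yl)-4H-chromen-4-one
Conditions: MeI (1.1 equiv), K2CO3 (1.2 equiv), acetone, rt
Reagents that add atoms: iodomethane, CI
Why: Williamson methylation under weak base should occur at the 7-OH, the more acidic phenol (conjugated with the C4 carbonyl), while the 5-OH is tied up in a hydrogen bond to that carbonyl, as is general for 5,7-dihydroxychromones.

Step 9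
Reactants: 15 5-hydroxy-7-methoxy-2-[4-(methoxymethoxy)phenoxy]-8-(3-methylbut-2-en-1-yl)-4H-chromen-4-one
Product: 16 7-O-methylepimedonin G, 5-hydroxy-2-(4-hydroxyphenoxy)-7-methoxy-8-(3-methylbut-2-en-1-yl)-4H-chromen-4-one
Conditions: aq. HCl (3 M), i-PrOH–THF, 40 °C
Reagents that add atoms: none
Why: Acid-catalysed hydrolysis of the methoxymethyl acetal through its oxocarbenium ion should free the 4'-phenol under conditions mild enough for the C2 aryl ether and for the prenyl alkene, which has no free ortho hydroxyl to cyclise onto once O7 is methylated.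

**Compound list**

1 | methyl acetoacetate | COC(=O)CC(C)=O | starting material
2 | prenyl bromide (1-bromo-3-methylbut-2-ene) | CC(C)=CCBr | starting material
3 | methyl 7-methyl-3-oxooct-6-enoate | COC(=O)CC(=O)CCC=C(C)C | intermediate
4 | 3,3-dichloroacrylic acid | OC(=O)C=C(Cl)Cl | starting material
5 | 3,3-dichloroacryloyl chloride | ClC(=O)C=C(Cl)Cl | intermediate
6 | methyl 2-(3,3-dichloroprop-2-enoyl)-3-hydroxy-7-methylocta-2,6-dienoate (enol form of the triketone, magnesium chelate in the flask) | COC(=O)C(C(=O)C=C(Cl)Cl)=C(O)CCC=C(C)C | intermediate (not isolated)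
7 | methyl 6-chloro-2-(4-methylpent-3-en-1-yl)-4-oxo-4H-pyran-3-carboxylate | COC(=O)c1c(CCC=C(C)C)oc(Cl)cc1=O | intermediate
8 | hydroquinone | Oc1ccc(O)cc1 | starting material
9 | 4-(methoxymethoxy)phenol | COCOc1ccc(O)cc1 | intermediate
10 | methyl 6-[4-(methoxymethoxy)phenoxy]-2-(4-methylpent-3-en-1-yl)-4-oxo-4H-pyran-3-carboxylate | COC(=O)c1c(CCC=C(C)C)oc(Oc2ccc(OCOC)cc2)cc1=O | intermediate
11 | lithium alkoxide of the N-methoxy-N-methyl hemiaminal at the acetyl carbon of 12 (tetrahedral Weinreb adduct, mixture of diastereomers) | [Li+].COC(=O)c1c(C(CC=C(C)C)C(C)([O-])N(C)OC)oc(Oc2ccc(OCOC)cc2)cc1=O | intermediate (not isolated)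
12 | methyl 6-[4-(methoxymethoxy)phenoxy]-2-(6-methyl-2-oxohept-5-en-3-yl)-4-oxo-4H-pyran-3-carboxylate (racemic at C8) | COC(=O)c1c(C(CC=C(C)C)C(C)=O)oc(Oc2ccc(OCOC)cc2)cc1=O | intermediate
13 | 2-[4-(methoxymethoxy)phenoxy]-8-(3-methylbut-2-en-1-yl)-4H-chromene-4,5,7(6H,8H)-trione (racemic at C8) | O=C1CC(=O)C(CC=C(C)C)c2oc(Oc3ccc(OCOC)cc3)cc(=O)c21 | intermediate (not isolated)
14 | 5,7-dihydroxy-2-[4-(methoxymethoxy)phenoxy]-8-(3-methylbut-2-en-1-yl)-4H-chromen-4-one | Oc1cc(O)c2c(=O)cc(Oc3ccc(OCOC)cc3)oc2c1CC=C(C)C | intermediate
15 | 5-hydroxy-7-methoxy-2-[4-(methoxymethoxy)phenoxy]-8-(3-methylbut-2-en-1-yl)-4H-chromen-4-one | COc1cc(O)c2c(=O)cc(Oc3ccc(OCOC)cc3)oc2c1CC=C(C)C | intermediate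
16 | 7-O-methylepimedonin G, 5-hydroxy-2-(4-hydroxyphenoxy)-7-methoxy-8-(3-methylbut-2-en-1-yl)-4H-chromen-4-one | COc1cc(O)c2c(=O)cc(Oc3ccc(O)cc3)oc2c1CC=C(C)C | target

**Step count**

Total step count: 9. Longest linear sequence: 7 steps (steps 1, 3, 5, 6, 7, 8 and 9, from methyl acetoacetate); steps 2 and 4 each prepare a coupling partner in one step.

**Steps most likely to fail**

Step 7 (ring A closure). The second deprotonation may remain incomplete. The C7 enolate oxygen may close onto the ester to give an enol lactone. The methoxide set free may exchange the aryloxy group at C2 by addition–elimination.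

The fallback brings the aryl ether in after ring A is closed and lets sulfur hold C2 meanwhile. It sets out from 7. NaSMe (THF, 0 °C) should give methyl 2-(4-methylpent-3-en-1-yl)-6-(methylsulfanyl)-4-oxo-4H-pyran-3-carboxylate F1. Lateral acetylation under the conditions of step 6 should give methyl 2-(6-methyl-2-oxohept-5-en-3-yl)-6-(methylsulfanyl)-4-oxo-4H-pyran-3-carboxylate F2. The same LiN(i-Pr)2 closure should give 5,7-dihydroxy-8-(3-methylbut-2-en-1-yl)-2-(methylsulfanyl)-4H-chromen-4-one F3, since a methylsulfanyl group is a far poorer leaving group towards methoxide than an aryloxide. Methylation as in step 8 should give 5-hydroxy-7-methoxy-8-(3-methylbut-2-en-1-yl)-2-(methylsulfanyl)-4H-chromen-4-one F4. Oxidation at sulfur with H2O2 and catalytic (NH4)6Mo7O24 in EtOH at 0 °C, chosen to spare the trisubstituted alkene, should give 5-hydroxy-2-(methanesulfonyl)-7-methoxy-8-(3-methylbut-2-en-1-yl)-4H-chromen-4-one F5. Displacement of methanesulfinate by 9 (K2CO3, DMF, rt), the established entry to 2-aryloxychromones, comes back to the route at 15.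

Step 6 (lateral acetylation). The doubly stabilised lateral anion may add too slowly to the amide, or be quenched by proton transfer from it; more reactive acetyl donors risk acylation at oxygen.

The fallback replaces acylation by aldol addition and oxidation. It sets out from 10. Its lateral anion (LiN(SiMe3)2, THF, −78 °C) would be added to acetaldehyde and quenched cold with AcOH, to prevent lactonisation onto the C5 ester and dehydration. This should give methyl 2-(2-hydroxy-6-methylhept-5-en-3-yl)-6-[4-(methoxymethoxy)phenoxy]-4-oxo-4H-pyran-3-carboxylate F6 as a mixture of diastereomers. Oxidation with Dess–Martin periodinane (NaHCO3, CH2Cl2, 0 °C) comes back to the route at 12.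

Step 3 (ring C formation). Acylation may occur at the enol oxygen, or the enolate may attack the dichlorovinyl terminus of 5. The vinylogous acid chloride 7 may also be consumed by the magnesium enolate or by pyridine in the same flask.

The fallback changes the carbon nucleophile to an enamine and separates acylation from ring closure. It sets out from 3. Condensation with pyrrolidine (toluene, reflux, Dean–Stark) should give methyl (2E)-7-methyl-3-(pyrrolidin-1-yl)octa-2,6-dienoate F7. C-acylation with 5 (Et3N, CH2Cl2, −20 °C → rt), the enamino ester acylation used in quinolone syntheses, should give methyl 2-(3,3-dichloroprop-2-enoyl)-7-methyl-3-(pyrrolidin-1-yl)octa-2,6-dienoate F8. Hydrolysis with aq. HCl (1 M) in THF comes back to the route at 6, here isolated as its enol, which would be closed to 7 with NaHCO3 in MeCN in the absence of any nucleophilic amine.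

**Further compounds**

F1 | step 7 | methyl 2-(4-methylpent-3-en-1-yl)-6-(methylsulfanyl)-4-oxo-4H-pyran-3-carboxylate | COC(=O)c1c(CCC=C(C)C)oc(SC)cc1=O
F2 | step 7 | methyl 2-(6-methyl-2-oxohept-5-en-3-yl)-6-(methylsulfanyl)-4-oxo-4H-pyran-3-carboxylate (racemic) | COC(=O)c1c(C(CC=C(C)C)C(C)=O)oc(SC)cc1=O
F3 | step 7 | 5,7-dihydroxy-8-(3-methylbut-2-en-1-yl)-2-(methylsulfanyl)-4H-chromen-4-one | CSc1cc(=O)c2c(O)cc(O)c(CC=C(C)C)c2o1
F4 | step 7 | 5-hydroxy-7-methoxy-8-(3-methylbut-2-en-1-yl)-2-(methylsulfanyl)-4H-chromen-4-one | CSc1cc(=O)c2c(O)cc(OC)c(CC=C(C)C)c2o1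
F5 | step 7 | 5-hydroxy-2-(methanesulfonyl)-7-methoxy-8-(3-methylbut-2-en-1-yl)-4H-chromen-4-one | CS(=O)(=O)c1cc(=O)c2c(O)cc(OC)c(CC=C(C)C)c2o1
F6 | step 6 | methyl 2-(2-hydroxy-6-methylhept-5-en-3-yl)-6-[4-(methoxymethoxy)phenoxy]-4-oxo-4H-pyran-3-carboxylate (mixture of diastereomers) | COC(=O)c1c(C(CC=C(C)C)C(C)O)oc(Oc2ccc(OCOC)cc2)cc1=O
F7 | step 3 | methyl (2E)-7-methyl-3-(pyrrolidin-1-yl)octa-2,6-dienoate | COC(=O)/C=C(/N1CCCC1)CCC=C(C)C
F8 | step 3 | methyl 2-(3,3-dichloroprop-2-enoyl)-7-methyl-3-(pyrrolidin-1-yl)octa-2,6-dienoate (push–pull alkene, geometry not fixed) | COC(=O)C(C(=O)C=C(Cl)Cl)=C(CCC=C(C)C)N1CCCC1
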